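The pyran ring is disconnected at C2–C3 and at O1–C8a, which separates acetaldehyde (O1, C2 and the 2-methyl group) from an aryl methyl ketone whose carbonyl carbon is C4 and whose C8a still carries fluorine. The key step joins the two in one operation: a catalytic enantioselective Mukaiyama aldol addition sets C2, and the alkoxide so formed closes the ring by SNAr at C8a. It exploits the fact that O1 sits ortho to the C4 branch on the resorcinol ring (C4a–C8a): a C4 carbonyl makes C3 nucleophilic and C8a electrophilic. The precursor is the enol silane of 2'-benzyloxy-6'-fluoroacetophenone. The naphthyl group then enters at C4, and hydrogenation anti to the 2-methyl group sets C4.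

Key step: step 3

Remark: chroman numbering (O1, C2, C3, C4, C4a, C5 to C8, C8a) is used throughout; the target is read as the (2S,4S) isomer, in which the 2-methyl and 4-aryl groups are cis; compounds 1, 4 and 7 are taken as commercial.

Step 1
Reactants: 1 1-(2-fluoro-6-hydroxyphenyl)ethan-1-one
Product: 2 1-[2-(benzyloxy)-6-fluorophenyl]ethan-1-one
Conditions: BnBr, K2CO3, DMF, 20 °C
Reagents that add atoms: benzyl bromide, BrCc1ccccc1
Why: Williamson etherification of the phenoxide masks the future C5 hydroxyl as a benzyl ether that should survive steps 2 to 5 and fall off in step 6.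

Step 2
Reactants: 2 1-[2-(benzyloxy)-6-fluorophenyl]ethan-1-one
Product: 3 {[1-(2-(benzyloxy)-6-fluorophenyl)ethenyl]oxy}(trimethyl)silane
Conditions: TMSOTf, Et3N, CH2Cl2, 0 °C
Reagents that add atoms: trimethylsilyl trifluoromethanesulfonate, C[Si](C)(C)OS(=O)(=O)C(F)(F)F
Why: Soft enolisation and O-silylation of the methyl ketone should give the enol silane needed as the Mukaiyama aldol donor, with the aryl fluoride and benzyl ether inert.

Step 3
Reactants: 3 {[1-(2-(benzyloxy)-6-fluorophenyl)ethenyl]oxy}(trimethyl)silane; 4 acetaldehyde
Product: 6 (2S)-5-(benzyloxy)-2-methyl-2,3-dihydro-4H-chromen-4-one, via silyl aldol adduct 5 (not isolated)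
Conditions: oxazaborolidinone from N-tosyl-(S)-tryptophan and n-BuB(OH)2 (20 mol %), EtCN, −78 °C; then TBAF, THF, −78 to 20 °C
Reagents that add atoms: none
Why: The boron Lewis acid binds acetaldehyde 4 and the terminal CH2 of enol silane 3 (future C3) adds to the re face of the aldehyde carbon (future C2) in an enantioselective Mukaiyama aldol addition, giving after silyl transfer the 3S silyl ether 5. Fluoride then frees the secondary alkoxide, which attacks the fluorine-bearing ring carbon (future C8a) by intramolecular SNAr through a Meisenheimer intermediate stabilised by the ortho ketone, so that the C2–C3 and O1–C8a bonds arise in one flask. The closest known reaction type is the domino aldol–SNAr annulation of ortho-fluoroaryl ketones. The only ring closed is the pyranone ring, by attack of O1 on the sp2 carbon C8a (formally 6-endo-trig with respect to the C4a=C8a bond that relays the charge to the ketone, followed by loss of fluoride). The C2 stereocentre is set by the catalyst alone; the (S)-tryptophan-derived catalyst is expected to expose the re face, and its enantiomer is used if the sense proves opposite. The step needs ring closure to outrun retro-aldol cleavage and E1cB dehydration of the alkoxide, which the six-membered transition state and the carbonyl-activated C–F carbon should secure at or below room temperature.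

Step 4
Reactants: 7 1,8-dimethoxynaphthalene
Product: 8 1-bromo-4,5-dimethoxynaphthalene
Conditions: NBS (1.0 equiv), MeCN, 0 to 20 °C
Reagents that add atoms: N-bromosuccinimide, O=C1CCC(=O)N1Br
Why: Electrophilic aromatic bromination should occur para to a methoxy group at the most activated unhindered position, and one equivalent of NBS at low temperature limits dibromination.

Step 5
Reactants: 8 1-bromo-4,5-dimethoxynaphthalene; 6 (2S)-5-(benzyloxy)-2-methyl-2,3-dihydro-4H-chromen-4-one
Product: 12 (2S)-5-(benzyloxy)-4-(4,5-dimethoxynaphthalen-1-yl)-2-methyl-2H-chromene, via aryllithium 9 (not isolated), via arylcerium dichloride 10 (not isolated), via tertiary carbinol 11 (not isolated)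
Conditions: 8, n-BuLi, THF, −78 °C; CeCl3, −78 °C; 6, −78 to 0 °C; 1 M HCl; then crude 11, p-TsOH·H2O (cat.), CH2Cl2, 0 °C
Reagents that add atoms: none
Why: Bromine–lithium exchange and transmetallation give a weakly basic organocerium reagent that should add 1,2 to the enolisable ketone without deprotonating C3 (so C2 is not scrambled by ring opening), and the doubly benzylic tertiary carbinol then loses water by E1 elimination to the conjugated 2H-chromene.

Step 6
Reactants: 12 (2S)-5-(benzyloxy)-4-(4,5-dimethoxynaphthalen-1-yl)-2-methyl-2H-chromene
Product: 13 cladonaphchrom B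
Conditions: H2 (1–4 bar), 10% Pd/C, EtOAc–EtOH, 20 °C
Reagents that add atoms: none
Why: Heterogeneous hydrogenation should add H2 syn to the C3=C4 bond from the face opposite the 2-methyl group, which places the C4 aryl group cis to the methyl group (4S), and the same catalyst cleaves the benzyl ether by hydrogenolysis to free the C5 phenol.

Compound list
1 | 1-(2-fluoro-6-hydroxyphenyl)ethan-1-one | CC(=O)c1c(O)cccc1F | starting material
2 | 1-[2-(benzyloxy)-6-fluorophenyl]ethan-1-one | CC(=O)c1c(OCc2ccccc2)cccc1F | intermediate
3 | {[1-(2-(benzyloxy)-6-fluorophenyl)ethenyl]oxy}(trimethyl)silane | C=C(O[Si](C)(C)C)c1c(OCc2ccccc2)cccc1F | intermediate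
4 | acetaldehyde | CC=O | starting material
5 | (3S)-1-[2-(benzyloxy)-6-fluorophenyl]-3-[(trimethylsilyl)oxy]butan-1-one | C[C@H](O[Si](C)(C)C)CC(=O)c1c(OCc2ccccc2)cccc1F | intermediate
6 | (2S)-5-(benzyloxy)-2-methyl-2,3-dihydro-4H-chromen-4-one | C[C@H]1CC(=O)c2c(OCc3ccccc3)cccc2O1 | intermediate
7 | 1,8-dimethoxynaphthalene | COc1cccc2cccc(OC)c12 | starting material
8 | 1-bromo-4,5-dimethoxynaphthalene | COc1ccc(Br)c2cccc(OC)c12 | intermediate
9 | (4,5-dimethoxynaphthalen-1-yl)lithium | [Li]c1ccc(OC)c2c(OC)cccc12 | intermediate
10 | dichloro(4,5-dimethoxynaphthalen-1-yl)cerium | Cl[Ce](Cl)c1ccc(OC)c2c(OC)cccc12 | intermediate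
11 | (2S)-5-(benzyloxy)-4-(4,5-dimethoxynaphthalen-1-yl)-2-methyl-3,4-dihydro-2H-chromen-4-ol (both C4 epimers) | C[C@H]1CC(O)(c2ccc(OC)c3c(OC)cccc23)c2c(OCc3ccccc3)cccc2O1 | intermediate
12 | (2S)-5-(benzyloxy)-4-(4,5-dimethoxynaphthalen-1-yl)-2-methyl-2H-chromene | C[C@H]1C=C(c2ccc(OC)c3c(OC)cccc23)c2c(OCc3ccccc3)cccc2O1 | intermediate
13 | cladonaphchrom B, (2S,4S)-4-(4,5-dimethoxynaphthalen-1-yl)-2-methyl-3,4-dihydro-2H-chromen-5-ol | COc1cccc2c([C@@H]3C[C@H](C)Oc4cccc(O)c43)ccc(OC)c12 | target

Total step count: 6. Longest linear sequence: 5 steps (steps 1, 2, 3, 5 and 6); step 4 is a one-step side branch.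

Steps most likely to fail

Step 3 (key step). The small aldehyde may be bound with too little facial bias. Under fluoride the alkoxide may also undergo retro-aldol cleavage or E1cB dehydration before it cyclises, or the chromanone may ring-open and re-close, each eroding yield or enantiomeric purity. The fallback makes the ring first without a stereocentre and installs C2 by reduction. Setting out from 2, Claisen condensation with ethyl acetate (NaH, THF, reflux) should give 1-[2-(benzyloxy)-6-fluorophenyl]butane-1,3-dione F1 as its enolate. On heating in DMF the enolate oxygen should displace fluoride to give 5-(benzyloxy)-2-methyl-4H-chromen-4-one F2, so the same two bonds are still formed in one operation. Asymmetric hydrogenation with Ru(cod)(2-methylallyl)2 and a chiral N-heterocyclic carbene ligand (enantiomer chosen for 2S) under H2 should give (2S,4R)-5-(benzyloxy)-2-methyl-3,4-dihydro-2H-chromen-4-ol F3. MnO2 oxidation of this benzylic alcohol comes back to 6.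

Step 5. The aryl metal may deprotonate C3 instead of adding, which returns ketone or leads to β-elimination of the phenoxide and loss of configurational purity at C2. Addition of the hindered naphthyl nucleophile may also be slow, and the allylic C2–O bond may ionise during the acid dehydration. The fallback is a cross-coupling that avoids both the carbanion addition and the acid. Setting out from 6, Tf2O with 2,6-di-tert-butyl-4-methylpyridine in CH2Cl2 should give (2S)-5-(benzyloxy)-2-methyl-2H-chromen-4-yl trifluoromethanesulfonate F4 without forming an enolate. Bromide 8 is converted (n-BuLi, THF, −78 °C; B(OiPr)3; aqueous acid) into (4,5-dimethoxynaphthalen-1-yl)boronic acid F5. Suzuki–Miyaura coupling of the two (Pd(OAc)2, SPhos, K3PO4, toluene–water, 80 °C) comes back to 12.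

Step 6. Facial selectivity may be insufficient, or the reaction may stall at the hindered trisubstituted alkene. Hydrogenolysis of the allylic C2–O bond before the alkene is saturated and partial saturation of the naphthalene are further risks. The fallback is an ionic reduction. Setting out from 12, CF3CO2H and Et3SiH in CH2Cl2 at low temperature protonate C3 and should deliver hydride axially to the C4 cation. This should give the diequatorial (2S,4S)-5-(benzyloxy)-4-(4,5-dimethoxynaphthalen-1-yl)-2-methyl-3,4-dihydro-2H-chromene F6. Hydrogenolysis of the benzyl ether alone (H2, 10% Pd/C, 1 atm, EtOAc) then comes back to 13.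

Further compounds
F1 | step 3 | 1-[2-(benzyloxy)-6-fluorophenyl]butane-1,3-dione | CC(=O)CC(=O)c1c(OCc2ccccc2)cccc1F
F2 | step 3 | 5-(benzyloxy)-2-methyl-4H-chromen-4-one | CC1=CC(=O)c2c(OCc3ccccc3)cccc2O1
F3 | step 3 | (2S,4R)-5-(benzyloxy)-2-methyl-3,4-dihydro-2H-chromen-4-ol | C[C@H]1C[C@@H](O)c2c(OCc3ccccc3)cccc2O1
F4 | step 5 | (2S)-5-(benzyloxy)-2-methyl-2H-chromen-4-yl trifluoromethanesulfonate | C[C@H]1C=C(OS(=O)(=O)C(F)(F)F)c2c(OCc3ccccc3)cccc2O1
F5 | step 5 | (4,5-dimethoxynaphthalen-1-yl)boronic acid | COc1ccc(B(O)O)c2cccc(OC)c12
F6 | step 6 | (2S,4S)-5-(benzyloxy)-4-(4,5-dimethoxynaphthalen-1-yl)-2-methyl-3,4-dihydro-2H-chromene | COc1cccc2c([C@@H]3C[C@H](C)Oc4cccc(OCc5ccccc5)c43)ccc(OC)c12
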